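The cyclohexenol ring (C1 carbinol, C2 bearing the acyloxymethyl group, C3 olefinic CH, C4 CH2, C5 bearing the side chain, C6 CH2) is read as a 3-substituted cyclobutanone (C1, C6, C5, C4) plus an alkyne (C2, C3). A nickel-catalysed insertion of a silyl-capped propargyl ether into the C1–C4 bond of the cyclobutanone forms C1–C2 and C3–C4 in one operation, expands the four-membered ring to a carvone-like enone and, by ligand-controlled choice between the enantiotopic ring bonds, sets C5. The side chain is attached beforehand by a ruthenium-catalysed alkene–alkyne coupling. Reduction, global desilylation and double acylation finish the route.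

Key step: step 7

Remark: the sense of induction of the chiral ligand in step 7 cannot be predicted, so the ligand antipode is fixed in a pilot run (both are available) and the C5 configuration is checked by correlation after step 8.

Step 1
Reactants: 1 (S)-2-methylglycidol
Product: 2 tert-butyldimethyl{[(2R)-2-methyloxiran-2-yl]methoxy}silane
Conditions: TBSCl, imidazole, CH2Cl2, 0 °C to rt
Reagents that add atoms: tert-butyldimethylsilyl chloride, CC(C)(C)[Si](C)(C)Cl
Why: Imidazole-promoted silyl ether formation on the primary alcohol leaves the epoxide and its quaternary stereocentre untouched; the descriptor changes from S to R only because the silyloxymethyl arm now outranks the oxirane CH2.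

Step 2
Reactants: 2 tert-butyldimethyl{[(2R)-2-methyloxiran-2-yl]methoxy}silane
Product: 3 (2R)-1-[(tert-butyldimethylsilyl)oxy]-2-methylpent-4-en-2-ol
Conditions: vinylmagnesium bromide, CuBr·SMe2 (10 mol%), THF, −40 °C to 0 °C; then H2O/aq. NH4Cl
Reagents that add atoms: vinylmagnesium bromide, C=C[Mg]Br
Why: Copper-catalysed Grignard opening of the 2,2-disubstituted epoxide is an SN2 attack at the unhindered CH2 terminus, so the tertiary carbinol stereocentre is carried over unchanged.

Step 3
Reactants: 4 methyl 3,3-dimethoxycyclobutane-1-carboxylate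
Product: 6 3-ethynyl-1,1-dimethoxycyclobutane, via ketal aldehyde 5 (not isolated)
Conditions: DIBAL-H (iBu2AlH), CH2Cl2, −78 °C; then MeOH, K2CO3, Ohira–Bestmann reagent, −78 °C to rt
Reagents that add atoms: Ohira–Bestmann reagent (dimethyl (1-diazo-2-oxopropyl)phosphonate), CC(=O)C(=[N+]=[N-])P(=O)(OC)OC
Why: One-pot partial reduction of the ester to the aldehyde followed by Seyferth–Gilbert homologation with the Ohira–Bestmann reagent should give the terminal alkyne under basic conditions that leave the dimethyl ketal intact.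

Step 4
Reactants: 6 3-ethynyl-1,1-dimethoxycyclobutane
Product: 7 3-ethynylcyclobutan-1-one
Conditions: 2 M aq. HCl, THF, rt; ether extract concentrated cold and used at once (volatile)
Reagents that add atoms: water, O
Why: Acid-catalysed ketal hydrolysis frees the ketone, and the terminal alkyne is inert to dilute acid.

Step 5
Reactants: 7 3-ethynylcyclobutan-1-one; 3 (2R)-1-[(tert-butyldimethylsilyl)oxy]-2-methylpent-4-en-2-ol
Product: 8 3-[(4E,6R)-7-[(tert-butyldimethylsilyl)oxy]-6-hydroxy-6-methylhepta-1,4-dien-2-yl]cyclobutan-1-one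
Conditions: [CpRu(MeCN)3]PF6 (10 mol%), acetone, rt
Reagents that add atoms: none
Why: Ruthenium-catalysed alkene–alkyne coupling (formal Alder–ene reaction) through a ruthenacyclopentene should join the alkene CH2 terminus to the internal alkyne carbon and, after β-hydride elimination and reductive elimination, give the branched 1,4-diene with an E olefin; the ketone, silyl ether and free tertiary alcohol are tolerated and the carbinol stereocentre is not involved.

Step 6
Reactants: 9 3-(trimethylsilyl)prop-2-yn-1-ol
Product: 10 tert-butyldimethyl{[3-(trimethylsilyl)prop-2-yn-1-yl]oxy}silane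
Conditions: TBSCl, imidazole, CH2Cl2, 0 °C to rt
Reagents that add atoms: tert-butyldimethylsilyl chloride, CC(C)(C)[Si](C)(C)Cl
Why: Routine silyl ether formation gives a propargylic ether that, unlike a propargylic ester, should not ionise on zerovalent nickel, while the C-silyl group is kept as a regiocontrol element.

Step 7
Reactants: 8 3-[(4E,6R)-7-[(tert-butyldimethylsilyl)oxy]-6-hydroxy-6-methylhepta-1,4-dien-2-yl]cyclobutan-1-one; 10 tert-butyldimethyl{[3-(trimethylsilyl)prop-2-yn-1-yl]oxy}silane
Product: 11 (5R)-2-{[(tert-butyldimethylsilyl)oxy]methyl}-5-[(4E,6R)-7-[(tert-butyldimethylsilyl)oxy]-6-hydroxy-6-methylhepta-1,4-dien-2-yl]-3-(trimethylsilyl)cyclohex-2-en-1-one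
Conditions: Ni(cod)2 (10 mol%), BINOL-derived N,N-bis(1-phenylethyl)phosphoramidite (20 mol%, all-like diastereomer, of the handedness that gives (5R)-11, as fixed by the pilot run), 10 (2.5 equiv), toluene, 80 °C
Reagents that add atoms: none
Why: Proposed new method: zerovalent nickel should couple the C=O of 8 and alkyne 10 by oxidative cyclisation to a spiro oxanickelacyclopentene (bond from the carbonyl carbon to the alkyne carbon bearing CH2OTBS), β-carbon elimination then opens the strained four-membered ring to a seven-membered nickelacycle, and C(sp2)–C(sp3) reductive elimination joins the silyl-bearing carbon to the former α-CH2. The closest known reaction types are the Ni(cod)2/PCy3-catalysed intermolecular insertion of internal alkynes into 3-substituted cyclobutanones, which is not enantioselective, and the nickel/chiral phosphoramidite-catalysed intramolecular olefin insertion that desymmetrises 3-substituted cyclobutanones; new here is enantiotopic-bond selection by a chiral ligand in the intermolecular alkyne case. The six-membered ring is closed not by cyclisation of a chain but by formal [4+2] ring expansion, the ring-closing event being reductive elimination from the seven-membered nickelacycle. The only new stereocentre, C5, arises when the ligand-bound nickel selects one of the two enantiotopic C(=O)–CH2 bonds of the prochiral cyclobutanone for β-carbon elimination, so it is under catalyst control and the remote side-chain carbinol plays no part (the R descriptor corresponds to S in the target because the silyl-bearing carbon raises the priority of the C4 branch). The step needs regioselectivity in the alkyne orientation, secured by the trimethylsilyl group, which in carbonyl–alkyne oxidative cyclisations on nickel ends up on the nickel-bound carbon, and chemoselectivity over the two side-chain olefins, which cannot form an unstrained nickelacycle with the ketone; the internal, silyl-capped alkyne should also resist oligomerisation.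

Step 8
Reactants: 11 (5R)-2-{[(tert-butyldimethylsilyl)oxy]methyl}-5-[(4E,6R)-7-[(tert-butyldimethylsilyl)oxy]-6-hydroxy-6-methylhepta-1,4-dien-2-yl]-3-(trimethylsilyl)cyclohex-2-en-1-one
Product: 12 (1S,5R)-2-{[(tert-butyldimethylsilyl)oxy]methyl}-5-[(4E,6R)-7-[(tert-butyldimethylsilyl)oxy]-6-hydroxy-6-methylhepta-1,4-dien-2-yl]-3-(trimethylsilyl)cyclohex-2-en-1-ol
Conditions: NaBH4, CeCl3·7H2O, MeOH, −78 °C to −20 °C
Reagents that add atoms: none
Why: Luche 1,2-reduction with axial hydride delivery to the half-chair enone whose C5 substituent is equatorial should give the pseudo-equatorial alcohol cis to the C5 substituent, as in the reduction of carvone to cis-carveol.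

Step 9
Reactants: 12 (1S,5R)-2-{[(tert-butyldimethylsilyl)oxy]methyl}-5-[(4E,6R)-7-[(tert-butyldimethylsilyl)oxy]-6-hydroxy-6-methylhepta-1,4-dien-2-yl]-3-(trimethylsilyl)cyclohex-2-en-1-ol
Product: 15 (1S,5S)-5-[(4E,6R)-6,7-dihydroxy-6-methylhepta-1,4-dien-2-yl]-2-(hydroxymethyl)cyclohex-2-en-1-ol, via C-silyl tetraol 13 (not isolated), via O-trimethylsilyl ether 14 (not isolated)
Conditions: TBAF (6 equiv), THF, rt, then 60 °C; aq. NH4Cl
Reagents that add atoms: none
Why: Fluoride cleaves both silyl ethers, and the freed primary allylic alkoxide, held cis to the trimethylsilyl group on the ring olefin, should trigger a 1,4 carbon-to-oxygen silyl shift (Brook rearrangement, hydroxyl-assisted protodesilylation of a vinylsilane) whose vinyl anion is protonated in place, the resulting silyl ether then being cleaved by fluoride.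

Step 10
Reactants: 15 (1S,5S)-5-[(4E,6R)-6,7-dihydroxy-6-methylhepta-1,4-dien-2-yl]-2-(hydroxymethyl)cyclohex-2-en-1-ol
Product: 16 {(4S,6S)-6-hydroxy-4-[(4E,6R)-6-hydroxy-6-methyl-7-(2-methylpropanoyloxy)hepta-1,4-dien-2-yl]cyclohex-1-en-1-yl}methyl 2-methylpropanoate
Conditions: isobutyryl chloride (2.1 equiv), 2,4,6-collidine, CH2Cl2, −78 °C to −40 °C
Reagents that add atoms: isobutyryl chloride, CC(C)C(=O)Cl
Why: Low-temperature acylation with an acid chloride and collidine discriminates kinetically between primary and secondary or tertiary hydroxyls, so only the two CH2OH groups should be esterified.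

Compound list
1 | (S)-2-methylglycidol, [(2S)-2-methyloxiran-2-yl]methanol | C1[C@@](C)(O1)CO | starting material
2 | tert-butyldimethyl{[(2R)-2-methyloxiran-2-yl]methoxy}silane | C1[C@@](C)(O1)CO[Si](C)(C)C(C)(C)C | intermediate
3 | (2R)-1-[(tert-butyldimethylsilyl)oxy]-2-methylpent-4-en-2-ol | C=CC[C@@](C)(O)CO[Si](C)(C)C(C)(C)C | intermediate
4 | methyl 3,3-dimethoxycyclobutane-1-carboxylate | COC(=O)C1CC(OC)(OC)C1 | starting material
5 | 3,3-dimethoxycyclobutane-1-carbaldehyde | O=CC1CC(OC)(OC)C1 | intermediate
6 | 3-ethynyl-1,1-dimethoxycyclobutane | C#CC1CC(OC)(OC)C1 | intermediate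
7 | 3-ethynylcyclobutan-1-one | C#CC1CC(=O)C1 | intermediate
8 | 3-[(4E,6R)-7-[(tert-butyldimethylsilyl)oxy]-6-hydroxy-6-methylhepta-1,4-dien-2-yl]cyclobutan-1-one | C=C(C/C=C/[C@@](C)(O)CO[Si](C)(C)C(C)(C)C)C1CC(=O)C1 | intermediate
9 | 3-(trimethylsilyl)prop-2-yn-1-ol | C[Si](C)(C)C#CCO | starting material
10 | tert-butyldimethyl{[3-(trimethylsilyl)prop-2-yn-1-yl]oxy}silane | C[Si](C)(C)C#CCO[Si](C)(C)C(C)(C)C | intermediate
11 | (5R)-2-{[(tert-butyldimethylsilyl)oxy]methyl}-5-[(4E,6R)-7-[(tert-butyldimethylsilyl)oxy]-6-hydroxy-6-methylhepta-1,4-dien-2-yl]-3-(trimethylsilyl)cyclohex-2-en-1-one | C=C(C/C=C/[C@@](C)(O)CO[Si](C)(C)C(C)(C)C)[C@H]1CC([Si](C)(C)C)=C(CO[Si](C)(C)C(C)(C)C)C(=O)C1 | intermediate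
12 | (1S,5R)-2-{[(tert-butyldimethylsilyl)oxy]methyl}-5-[(4E,6R)-7-[(tert-butyldimethylsilyl)oxy]-6-hydroxy-6-methylhepta-1,4-dien-2-yl]-3-(trimethylsilyl)cyclohex-2-en-1-ol | C=C(C/C=C/[C@@](C)(O)CO[Si](C)(C)C(C)(C)C)[C@H]1CC([Si](C)(C)C)=C(CO[Si](C)(C)C(C)(C)C)[C@@H](O)C1 | intermediate
13 | (1S,5R)-5-[(4E,6R)-6,7-dihydroxy-6-methylhepta-1,4-dien-2-yl]-2-(hydroxymethyl)-3-(trimethylsilyl)cyclohex-2-en-1-ol | C=C(C/C=C/[C@@](C)(O)CO)[C@H]1CC([Si](C)(C)C)=C(CO)[C@@H](O)C1 | intermediate
14 | (1S,5S)-5-[(4E,6R)-6,7-dihydroxy-6-methylhepta-1,4-dien-2-yl]-2-{[(trimethylsilyl)oxy]methyl}cyclohex-2-en-1-ol | C=C(C/C=C/[C@@](C)(O)CO)[C@H]1CC=C(CO[Si](C)(C)C)[C@@H](O)C1 | intermediate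
15 | (1S,5S)-5-[(4E,6R)-6,7-dihydroxy-6-methylhepta-1,4-dien-2-yl]-2-(hydroxymethyl)cyclohex-2-en-1-ol | C=C(C/C=C/[C@@](C)(O)CO)[C@H]1CC=C(CO)[C@@H](O)C1 | intermediate
16 | {(4S,6S)-6-hydroxy-4-[(4E,6R)-6-hydroxy-6-methyl-7-(2-methylpropanoyloxy)hepta-1,4-dien-2-yl]cyclohex-1-en-1-yl}methyl 2-methylpropanoate | C=C(C/C=C/[C@@](C)(O)COC(=O)C(C)C)[C@H]1CC=C(COC(=O)C(C)C)[C@@H](O)C1 | target

Total step count: 10. Longest linear sequence: 7 steps (steps 3, 4, 5, 7, 8, 9 and 10, from 4 to 16).

Steps most likely to fail

Step 7. The ligand may discriminate poorly between the two enantiotopic ring bonds, the alkyne may insert with eroded regiocontrol, or the catalyst may be diverted into alkyne oligomerisation. The fallback sets out from 8 and 10 and returns at 12. The insertion is run under the established achiral conditions (Ni(cod)2, PCy3, toluene, 100 °C), which should give 11 together with its ring epimer, the (5S)-enone F1. Luche reduction of the mixture as in step 8 should give 12 and the (1R,5S)-cis-alcohol F2. These two differ in the configuration of the ring carbinol, so an acylating lipase (Amano lipase PS or CAL-B, vinyl acetate, MTBE, 30 °C), following the usual enantiopreference of lipases for secondary alcohols, is expected to convert F2 into the (1R,5S)-acetate F3 and leave 12 untouched. Chromatography then returns 12 to the route.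

Step 5. The regioisomeric ruthenacycle may lead to the linear coupling isomer, or the skipped diene may isomerise. The fallback sets out from 6 and 2 and returns at 8. Indium-mediated Markovnikov allylation of alkyne 6 (indium metal, allyl bromide, THF, rt) should give 1,1-dimethoxy-3-(penta-1,4-dien-2-yl)cyclobutane F4. Epoxide 2 is homologated with dimethylsulfonium methylide (trimethylsulfonium iodide, n-BuLi, THF, −10 °C to rt) to the tertiary vinyl carbinol (2R)-1-[(tert-butyldimethylsilyl)oxy]-2-methylbut-3-en-2-ol F5. Cross-metathesis of the two (second-generation Hoveyda–Grubbs catalyst, RuCl2(H2IMes)(=CH-C6H4-2-OiPr), CH2Cl2, 40 °C) should engage only the monosubstituted olefin of F4 and give the E-configured ketal diene F6. Mild hydrolysis (oxalic acid on wet silica gel, CH2Cl2, rt) then gives 8.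

Step 9. Carbon-to-oxygen silyl transfer may stall at the hindered tetrasubstituted vinylsilane, or prolonged heating with basic fluoride may isomerise the skipped diene. The fallback sets out from 8 and returns at 15, and changes the silicon placeholder instead of the conditions. Commercial tert-butyldimethyl(prop-2-yn-1-yloxy)silane is C-silylated (n-BuLi, then benzylchlorodimethylsilane, THF, −78 °C) to benzyl{3-[(tert-butyldimethylsilyl)oxy]prop-1-yn-1-yl}dimethylsilane F7. This is used in step 7 in place of 10 to give the benzyldimethylsilyl enone F8, and Luche reduction as in step 8 gives the benzyldimethylsilyl allylic alcohol F9. TBAF at rt should first remove the benzyl group from silicon, and the resulting fluorosilane leaves the ring carbon without help from the neighbouring alkoxide while both silyl ethers are cleaved, giving 15.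

Further compounds
F1 | step 7 | (5S)-2-{[(tert-butyldimethylsilyl)oxy]methyl}-5-[(4E,6R)-7-[(tert-butyldimethylsilyl)oxy]-6-hydroxy-6-methylhepta-1,4-dien-2-yl]-3-(trimethylsilyl)cyclohex-2-en-1-one | C=C(C/C=C/[C@@](C)(O)CO[Si](C)(C)C(C)(C)C)[C@@H]1CC([Si](C)(C)C)=C(CO[Si](C)(C)C(C)(C)C)C(=O)C1
F2 | step 7 | (1R,5S)-2-{[(tert-butyldimethylsilyl)oxy]methyl}-5-[(4E,6R)-7-[(tert-butyldimethylsilyl)oxy]-6-hydroxy-6-methylhepta-1,4-dien-2-yl]-3-(trimethylsilyl)cyclohex-2-en-1-ol | C=C(C/C=C/[C@@](C)(O)CO[Si](C)(C)C(C)(C)C)[C@@H]1CC([Si](C)(C)C)=C(CO[Si](C)(C)C(C)(C)C)[C@H](O)C1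
F3 | step 7 | (1R,5S)-2-{[(tert-butyldimethylsilyl)oxy]methyl}-5-[(4E,6R)-7-[(tert-butyldimethylsilyl)oxy]-6-hydroxy-6-methylhepta-1,4-dien-2-yl]-3-(trimethylsilyl)cyclohex-2-en-1-yl acetate | C=C(C/C=C/[C@@](C)(O)CO[Si](C)(C)C(C)(C)C)[C@@H]1CC([Si](C)(C)C)=C(CO[Si](C)(C)C(C)(C)C)[C@H](OC(C)=O)C1
F4 | step 5 | 1,1-dimethoxy-3-(penta-1,4-dien-2-yl)cyclobutane | C=CCC(=C)C1CC(OC)(OC)C1
F5 | step 5 | (2R)-1-[(tert-butyldimethylsilyl)oxy]-2-methylbut-3-en-2-ol | C=C[C@@](C)(O)CO[Si](C)(C)C(C)(C)C
F6 | step 5 | (2R,3E)-1-[(tert-butyldimethylsilyl)oxy]-6-(3,3-dimethoxycyclobutyl)-2-methylhepta-3,6-dien-2-ol | C=C(C/C=C/[C@@](C)(O)CO[Si](C)(C)C(C)(C)C)C1CC(OC)(OC)C1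
F7 | step 9 | benzyl{3-[(tert-butyldimethylsilyl)oxy]prop-1-yn-1-yl}dimethylsilane | C[Si](C)(Cc1ccccc1)C#CCO[Si](C)(C)C(C)(C)C
F8 | step 9 | (5R)-3-[benzyl(dimethyl)silyl]-2-{[(tert-butyldimethylsilyl)oxy]methyl}-5-[(4E,6R)-7-[(tert-butyldimethylsilyl)oxy]-6-hydroxy-6-methylhepta-1,4-dien-2-yl]cyclohex-2-en-1-one | C=C(C/C=C/[C@@](C)(O)CO[Si](C)(C)C(C)(C)C)[C@H]1CC([Si](C)(C)Cc2ccccc2)=C(CO[Si](C)(C)C(C)(C)C)C(=O)C1
F9 | step 9 | (1S,5R)-3-[benzyl(dimethyl)silyl]-2-{[(tert-butyldimethylsilyl)oxy]methyl}-5-[(4E,6R)-7-[(tert-butyldimethylsilyl)oxy]-6-hydroxy-6-methylhepta-1,4-dien-2-yl]cyclohex-2-en-1-ol | C=C(C/C=C/[C@@](C)(O)CO[Si](C)(C)C(C)(C)C)[C@H]1CC([Si](C)(C)Cc2ccccc2)=C(CO[Si](C)(C)C(C)(C)C)[C@@H](O)C1
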